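**Plan**

1. Backbone numbering C1–C23 runs from the ethyl end of the ethylpyranone: ring B = C3–C7 plus O, acetate on C9, propionate on C11, ring A = C15–C19 plus O, carbinol C21.
2. Retrosynthetic cuts, in order: the two ester C–O bonds; ring A (O–C15/C19 closure, C15–C16 aldol bond); ring B (O–C3/C7 closure, C6–C7 aldol bond); C11–C12 (boron-to-carbon shift onto a C12–C15 alkenyl unit); then C10–C11, C9–C10 and C8–C9.
3. Enabling feature: C8–C11 is an unbroken run of four CHX carbons (Me, O, Me, O) in which C9/C10/C11 are all-anti and only C8/C9 is syn. C9, C10 and C11 can therefore be inserted one at a time into the C–B bond of a C8 boronic ester under a single diol director.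
4. Forward order: methylboronate → C8 boronate 7 → C8–C11 tetrad 14 (step 3) → C7 acetal → C11–C12 coupling → ring B (step 11) → ring A (step 18) → ether-to-ester exchange at C11, then C9 → desilylation at C21.
5. Stereochemistry: C8–C11 from (S,S)-1,2-dicyclohexylethane-1,2-diol (C8 by reversed substituent order); C11 retained in the boron-to-carbon shift; E-C12=C13 from a Z-iodide through anti migration and anti elimination; C14 from methyl (R)-3-hydroxy-2-methylpropanoate; C20/C21 from an Evans syn aldol.

Key step: step 3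

Remark: in step 3 the three homologation cycles are run as one telescoped sequence; the boronic esters between 7 and 14 are carried on as crude concentrates after extractive work-up and are therefore entered as not isolated.
Remark: 4-methylheptane-3,5-dione, methyl (R)-3-hydroxy-2-methylpropanoate and (R)-4-benzyl-3-propionyloxazolidin-2-one are taken as purchased.

**Route**

Step 1
Reactants: 1 methylboronic acid; 2 (1S,2S)-1,2-dicyclohexylethane-1,2-diol
Product: 3 (4S,5S)-4,5-dicyclohexyl-2-methyl-1,3,2-dioxaborolane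
Conditions: MgSO4, Et2O, rt
Reagents that add atoms: none
Why: Boronic ester formation by condensation of a boronic acid with a 1,2-diol is driven to completion by the drying agent and installs the C2-symmetric director without creating a stereocentre.

Step 2
Reactants: 3; 4 dichloromethane; 5 vinylmagnesium bromide
Product: 7 (4S,5S)-2-[(2S)-but-3-en-2-yl]-4,5-dicyclohexyl-1,3,2-dioxaborolane, via 1-chloroethyl boronate 6 (not isolated)
Conditions: CH2Cl2, n-BuLi, THF, −100 °C; 3; ZnCl2, −100 °C → rt; then CH2=CHMgBr, −78 °C → rt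
Reagents that add atoms: dichloromethane, ClCCl; vinylmagnesium bromide, C=C[Mg]Br
Why: Matteson homologation in reversed substituent order should let the methyl group migrate from boron to the dichloromethyl carbon under control of the (S,S)-diol to give the (R)-chloride 6, after which the vinyl Grignard reagent adds to boron and displaces chloride with inversion, setting C8 (S in 7) as a configurationally stable α-methylallyl boronic ester whose vinyl group stands for C7.

Step 3
Reactants: 7; 4 dichloromethane; 8 methylmagnesium bromide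
Product: 14 (4S,5S)-4,5-dicyclohexyl-2-[(1S,2S,3R,4S)-1-(4-methoxybenzyloxy)-2,4-dimethyl-3-(naphthalen-2-ylmethoxy)hex-5-enyl]-1,3,2-dioxaborolane, via C9 chloro boronate 9 (not isolated), via C9 ether boronate 10 (not isolated), via C10 chloro boronate 11 (not isolated), via C10 methyl boronate 12 (not isolated), via C11 chloro boronate 13 (not isolated)
Conditions: three cycles of [CH2Cl2, n-BuLi, THF, −100 °C; ZnCl2, −100 °C → rt], each followed by chloride displacement: (a) NaH, naphthalen-2-ylmethanol, THF/DMSO, 0 °C → rt; (b) MeMgBr, THF, −78 °C → rt; (c) NaH, 4-methoxybenzyl alcohol, THF/DMSO, 0 °C → rt; extractive work-up between cycles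
Reagents that add atoms: dichloromethane, ClCCl; naphthalen-2-ylmethanol (as sodium alkoxide), OCc1ccc2ccccc2c1; methylmagnesium bromide, C[Mg]Br; 4-methoxybenzyl alcohol (as sodium alkoxide), COc1ccc(CO)cc1
Why: In each cycle LiCHCl2 adds to boron and ZnCl2 assists the 1,2-shift of the chain carbon from boron to the carbenoid carbon with loss of one chloride, after which the alkoxide or Grignard reagent adds to boron and migrates with inversion to expel the second chloride, so that C8–C9, C9–C10 and C10–C11 should form in turn. The closest known reaction type is the iterated Matteson homologation of chiral diol boronic esters with alkoxide and Grignard displacements. No ring closes. C9, C10 and C11 are each set by the (S,S)-dicyclohexylethanediol on boron, which decides which chloride leaves, together with the stereospecific inversion in the displacement; the same director acting three times gives the all-anti C9/C10/C11 array, while C8 is carried through because a migrating carbon keeps its configuration. The step needs high diastereoselection in every insertion, 1,2- rather than 1,3-migration of the allylic C8 group in the first cycle and no epimerisation of the α-chloro boronates. These are secured by the covalently bound director, by the slow allylic boron shift of boronic esters and by ZnCl2, which scavenges free chloride.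

Step 4
Reactants: 14
Product: 16 (4S,5S)-4,5-dicyclohexyl-2-[(1S,2S,3S,4R)-5,5-dimethoxy-1-(4-methoxybenzyloxy)-2,4-dimethyl-3-(naphthalen-2-ylmethoxy)pentyl]-1,3,2-dioxaborolane, via C7 aldehyde 15 (not isolated)
Conditions: OsO4 (cat.), NaIO4, 2,6-lutidine, dioxane/H2O, rt; then HC(OMe)3, PPTS (cat.), MeOH, rt
Reagents that add atoms: trimethyl orthoformate, COC(OC)OC
Why: Lemieux–Johnson cleavage should remove the terminal carbon of the only alkene without touching the arylmethyl ethers or the C–B bond, and acid-catalysed acetalisation masks the C7 aldehyde before a second alkene and an organolithium are introduced; no stereocentre is formed and the buffered conditions should not enolise C8.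

Step 5
Reactants: 17 methyl (R)-3-hydroxy-2-methylpropanoate
Product: 18 methyl (R)-3-(tert-butyldiphenylsilyloxy)-2-methylpropanoate
Conditions: t-BuPh2SiCl, imidazole, CH2Cl2, rt
Reagents that add atoms: tert-butyl(chloro)diphenylsilane, CC(C)(C)[Si](Cl)(c1ccccc1)c1ccccc1
Why: Imidazole-promoted silylation protects the primary hydroxyl as an ether stable to organolithiums and mild acid; the stereocentre (future C14) is not involved.

Step 6
Reactants: 18
Product: 19 (R)-3-(tert-butyldiphenylsilyloxy)-2-methylpropanal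
Conditions: i-Bu2AlH, CH2Cl2, −78 °C
Reagents that add atoms: none
Why: Partial ester reduction with i-Bu2AlH at low temperature should stop at the tetrahedral aluminate, which releases the aldehyde on work-up without touching the α-stereocentre.

Step 7
Reactants: 19; 20 ethyltriphenylphosphonium iodide
Product: 21 tert-butyl{[(2S,3Z)-4-iodo-2-methylpent-3-enyl]oxy}diphenylsilane
Conditions: EtPPh3I, n-BuLi, THF, rt; I2, −78 °C; NaN(SiMe3)2, −20 °C; 19, −78 °C → rt
Reagents that add atoms: ethyltriphenylphosphonium iodide, CC[P+](c1ccccc1)(c1ccccc1)c1ccccc1.[I-]; iodine, II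
Why: Stork–Zhao-type Wittig olefination with the α-iodo ylide should give the Z-2-iodoalkene (iodine cis to the C14 carbon) through the kinetic cis-oxaphosphetane of a non-stabilised ylide, at a temperature low enough to keep the α-stereocentre intact.

Step 8
Reactants: 16; 21
Product: 24 tert-butyl{[(2S,3E,5R,6R,7S,8R)-9,9-dimethoxy-5-(4-methoxybenzyloxy)-2,4,6,8-tetramethyl-7-(naphthalen-2-ylmethoxy)non-3-enyl]oxy}diphenylsilane, via lithium alkenylborate 22 (not isolated), via iodo boronate 23 (not isolated)
Conditions: 21, t-BuLi, Et2O, −78 °C; 16, THF, −78 °C; I2, MeOH, −78 °C; NaOMe, MeOH, −78 °C → rt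
Reagents that add atoms: none
Why: Proposed new method: the alkenyllithium formed from 21 with retention should add to boron of 16 to give borate 22; iodine then forms an iodonium ion on the alkene and triggers anti 1,2-migration of C11 from boron to C12 with retention at C11, and methoxide induces anti elimination of boron and iodide from 23, the two anti events converting the Z-iodide geometry into the E-C12=C13 alkene. The closest known reaction type is the Zweifel olefination of secondary alkyl boronic esters with 1-substituted alkenyllithiums, and migration of α-alkoxyalkyl groups in borate complexes is established by the homologations of step 3, but the combination on an α-alkoxy, β-branched dicyclohexylethanediol boronate is not.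

Step 9
Reactants: 24
Product: 25 (2R,3S,4R,5R,6E,8S)-9-(tert-butyldiphenylsilyloxy)-5-(4-methoxybenzyloxy)-2,4,6,8-tetramethyl-3-(naphthalen-2-ylmethoxy)non-6-enal
Conditions: PPTS (cat.), acetone/H2O, 50 °C
Reagents that add atoms: water, O
Why: Acid-catalysed acetal hydrolysis should unmask the C7 aldehyde under conditions mild enough for the arylmethyl and silyl ethers and without enolising C8.

Step 10
Reactants: 25; 26 4-methylheptane-3,5-dione
Product: 27 C7-hydroxy C3,C5-diketone (backbone C1–C15; C8–C14 as in 25; mixture at C4/C6/C7)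
Conditions: 26, LiN(i-Pr)2 (2 equiv per 26), THF, −78 → 0 °C; then 25, −78 °C
Reagents that add atoms: 4-methylheptane-3,5-dione, CCC(=O)C(C)C(=O)CC
Why: Aldol addition of the β-diketone dianion through its more nucleophilic terminal carbon should form C6–C7; the new centres at C4, C6 and C7 vanish when ring B is formed, so no control is needed.

Step 11
Reactants: 27
Product: 29 2-[(2R,3S,4R,5R,6E,8S)-9-(tert-butyldiphenylsilyloxy)-5-(4-methoxybenzyloxy)-4,6,8-trimethyl-3-(naphthalen-2-ylmethoxy)non-6-en-2-yl]-6-ethyl-3,5-dimethyl-4H-pyran-4-one, via C3/C5/C7 triketone 28 (not isolated)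
Conditions: Dess–Martin periodinane, NaHCO3, CH2Cl2, 0 °C → rt; then PPh3, CCl4, THF, rt
Reagents that add atoms: none
Why: Dess–Martin oxidation should give the 3,5,7-triketone, and Appel-type activation of one enol oxygen by PPh3/CCl4 lets the other terminal enol oxygen close ring B (six-membered O–C closure) under near-neutral conditions intended to spare the C8 stereocentre next to the new ring.

Step 12
Reactants: 29
Product: 30 C15 alcohol (29 without the silyl group; configuration unchanged)
Conditions: Bu4NF, THF, 0 °C → rt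
Reagents that add atoms: none
Why: Fluoride-mediated desilylation should free the C15 hydroxyl, the pyranone and the arylmethyl ethers being inert to fluoride.

Step 13
Reactants: 31 (R)-4-benzyl-3-propionyloxazolidin-2-one; 32 propanal
Product: 33 (R)-4-benzyl-3-[(2R,3S)-3-hydroxy-2-methylpentanoyl]oxazolidin-2-one
Conditions: Bu2BOTf, Et3N, CH2Cl2, −78 → 0 °C; 32, −78 → 0 °C; then pH 7 buffer, MeOH, H2O2
Reagents that add atoms: propanal, CCC=O
Why: Evans syn aldol reaction: the Z-boron enolate adds to propanal through a chair transition state in which the (R)-benzyl auxiliary shields one enolate face, which should set the future C20 (R) and C21 (S) in a syn relationship.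

Step 14
Reactants: 33
Product: 34 (2R,3S)-3-hydroxy-N-methoxy-N,2-dimethylpentanamide
Conditions: MeNH(OMe)·HCl, AlMe3, CH2Cl2, 0 °C → rt
Reagents that add atoms: N,O-dimethylhydroxylamine hydrochloride, CNOC.Cl
Why: Aluminium-amide transamination of the N-acyl oxazolidinone should release the auxiliary and give the N-methoxy-N-methylamide without affecting either stereocentre.

Step 15
Reactants: 34
Product: 35 (2R,3S)-3-(tert-butyldimethylsilyloxy)-N-methoxy-N,2-dimethylpentanamide
Conditions: t-BuMe2SiOTf, 2,6-lutidine, CH2Cl2, −78 → 0 °C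
Reagents that add atoms: tert-butyldimethylsilyl trifluoromethanesulfonate, CC(C)(C)[Si](C)(C)OS(=O)(=O)C(F)(F)F
Why: Silylation with the silyl triflate protects the secondary C21 hydroxyl as an ether meant to survive strong base, oxidation and mild acid until the last step.

Step 16
Reactants: 35; 36 pentan-3-one
Product: 37 (6R,7S)-7-(tert-butyldimethylsilyloxy)-4,6-dimethylnonane-3,5-dione (C4 epimers and enol forms)
Conditions: 36, LiN(i-Pr)2, THF, −78 °C; then 35, −78 → 0 °C
Reagents that add atoms: pentan-3-one, CCC(=O)CC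
Why: Claisen-type acylation of the ketone lithium enolate by the N-methoxy-N-methylamide should stop at the chelated tetrahedral adduct and give the β-diketone on work-up, the hindered amide α-centre (C20) not being deprotonated at low temperature.

Step 17
Reactants: 30; 37
Product: 39 C15-hydroxy C17,C19-diketone (full C1–C23 backbone; mixture at C15/C16/C18), via C15 aldehyde 38 (not isolated)
Conditions: Dess–Martin periodinane, NaHCO3, CH2Cl2, 0 °C; then 37, LiN(i-Pr)2 (2 equiv per 37), THF, −78 → 0 °C, crude 38 added at −78 °C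
Reagents that add atoms: none
Why: Dess–Martin oxidation should give the β,γ-unsaturated aldehyde, which is used at once in an aldol addition of the β-diketone dianion through its less substituted terminal carbon (C16) to form C15–C16; the new centres disappear in ring A, and the low temperature is intended to keep C14 from enolising.

Step 18
Reactants: 39
Product: 41 bis-pyranone with C9 2-naphthylmethyl ether, C11 4-methoxybenzyl ether, C21 tert-butyldimethylsilyl ether (8R,9S,10R,11R,12E,14S,20R,21S), via C15/C17/C19 triketone 40 (not isolated)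
Conditions: Dess–Martin periodinane, NaHCO3, CH2Cl2, 0 °C → rt; then PPh3, CCl4, THF, rt
Reagents that add atoms: none
Why: Dess–Martin oxidation to the 15,17,19-triketone followed by PPh3/CCl4 cyclodehydration should close ring A by attack of one terminal enol oxygen on the other, activated enol carbon (six-membered O–C closure) under near-neutral conditions chosen to preserve C14 and C20.

Step 19
Reactants: 41
Product: 42 C11 alcohol (41 without the 4-methoxybenzyl group; configuration unchanged)
Conditions: DDQ (1.2 equiv), CH2Cl2/pH 7 buffer, 0 °C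
Reagents that add atoms: none
Why: Oxidative ether cleavage by DDQ (hydride abstraction from the more electron-rich benzylic position, then hydrolysis of the oxocarbenium ion) should be faster for the 4-methoxybenzyl than for the 2-naphthylmethyl ether at 0 °C with a near-stoichiometric charge of oxidant.

Step 20
Reactants: 42; 43 propionic anhydride
Product: 44 C11 propionate (C9 2-naphthylmethyl ether and C21 silyl ether retained)
Conditions: (EtCO)2O, Et3N, DMAP (cat.), CH2Cl2, 0 °C → rt
Reagents that add atoms: propionic anhydride, CCC(=O)OC(=O)CC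
Why: DMAP-catalysed acylation of the allylic C11 hydroxyl should install the propionate with retention, since the C–O bond is not broken.

Step 21
Reactants: 44
Product: 45 C9 alcohol (44 without the 2-naphthylmethyl group; configuration unchanged)
Conditions: DDQ (3 equiv), CH2Cl2/H2O, rt
Reagents that add atoms: none
Why: Oxidative cleavage of the 2-naphthylmethyl ether with excess DDQ at room temperature should free the C9 hydroxyl while the esters, the silyl ether and the pyranones are inert.

Step 22
Reactants: 45; 46 acetic anhydride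
Product: 47 C9 acetate C11 propionate C21 tert-butyldimethylsilyl ether
Conditions: Ac2O, pyridine, DMAP (cat.), CH2Cl2, rt
Reagents that add atoms: acetic anhydride, CC(=O)OC(C)=O
Why: DMAP-catalysed acetylation of the C9 hydroxyl directly after its release should forestall 1,3-acyl migration from C11.

Step 23
Reactants: 47
Product: 48 CNP0265513.2 (target)
Conditions: HF·pyridine, pyridine, THF, 0 °C → rt
Reagents that add atoms: none
Why: Fluoride-mediated desilylation with buffered HF·pyridine should remove the silyl ether at C21 without hydrolysing or migrating either ester, giving the target.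

**Compound list**

1 | methylboronic acid | CB(O)O | starting material
2 | (1S,2S)-1,2-dicyclohexylethane-1,2-diol | O[C@@H](C1CCCCC1)[C@@H](O)C1CCCCC1 | starting material
3 | (4S,5S)-4,5-dicyclohexyl-2-methyl-1,3,2-dioxaborolane | CB1O[C@@H](C2CCCCC2)[C@@H](O1)C1CCCCC1 | intermediate
4 | dichloromethane | ClCCl | starting material
5 | vinylmagnesium bromide | C=C[Mg]Br | starting material
6 | (4S,5S)-2-[(1R)-1-chloroethyl]-4,5-dicyclohexyl-1,3,2-dioxaborolane | C[C@H](Cl)B1O[C@@H](C2CCCCC2)[C@@H](O1)C1CCCCC1 | intermediate (not isolated)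
7 | (4S,5S)-2-[(2S)-but-3-en-2-yl]-4,5-dicyclohexyl-1,3,2-dioxaborolane | C=C[C@H](C)B1O[C@@H](C2CCCCC2)[C@@H](O1)C1CCCCC1 | intermediate
8 | methylmagnesium bromide | C[Mg]Br | starting material
9 | (4S,5S)-2-[(1R,2S)-1-chloro-2-methylbut-3-enyl]-4,5-dicyclohexyl-1,3,2-dioxaborolane | C=C[C@H](C)[C@H](Cl)B1O[C@@H](C2CCCCC2)[C@@H](O1)C1CCCCC1 | intermediate (not isolated)
10 | (4S,5S)-4,5-dicyclohexyl-2-[(1S,2S)-2-methyl-1-(naphthalen-2-ylmethoxy)but-3-enyl]-1,3,2-dioxaborolane | C=C[C@H](C)[C@@H](OCc1ccc2ccccc2c1)B1O[C@@H](C2CCCCC2)[C@@H](O1)C1CCCCC1 | intermediate (not isolated)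
11 | (4S,5S)-2-[(1R,2R,3S)-1-chloro-3-methyl-2-(naphthalen-2-ylmethoxy)pent-4-enyl]-4,5-dicyclohexyl-1,3,2-dioxaborolane | C=C[C@H](C)[C@@H](OCc1ccc2ccccc2c1)[C@H](Cl)B1O[C@@H](C2CCCCC2)[C@@H](O1)C1CCCCC1 | intermediate (not isolated)
12 | (4S,5S)-4,5-dicyclohexyl-2-[(2R,3S,4S)-4-methyl-3-(naphthalen-2-ylmethoxy)hex-5-en-2-yl]-1,3,2-dioxaborolane | C=C[C@H](C)[C@@H](OCc1ccc2ccccc2c1)[C@@H](C)B1O[C@@H](C2CCCCC2)[C@@H](O1)C1CCCCC1 | intermediate (not isolated)
13 | (4S,5S)-2-[(1R,2R,3R,4S)-1-chloro-2,4-dimethyl-3-(naphthalen-2-ylmethoxy)hex-5-enyl]-4,5-dicyclohexyl-1,3,2-dioxaborolane | C=C[C@H](C)[C@@H](OCc1ccc2ccccc2c1)[C@@H](C)[C@H](Cl)B1O[C@@H](C2CCCCC2)[C@@H](O1)C1CCCCC1 | intermediate (not isolated)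
14 | (4S,5S)-4,5-dicyclohexyl-2-[(1S,2S,3R,4S)-1-(4-methoxybenzyloxy)-2,4-dimethyl-3-(naphthalen-2-ylmethoxy)hex-5-enyl]-1,3,2-dioxaborolane | C=C[C@H](C)[C@@H](OCc1ccc2ccccc2c1)[C@@H](C)[C@@H](OCc1ccc(OC)cc1)B1O[C@@H](C2CCCCC2)[C@@H](O1)C1CCCCC1 | intermediate
15 | (2R,3S,4S,5S)-5-[(4S,5S)-4,5-dicyclohexyl-1,3,2-dioxaborolan-2-yl]-5-(4-methoxybenzyloxy)-2,4-dimethyl-3-(naphthalen-2-ylmethoxy)pentanal | O=C[C@H](C)[C@@H](OCc1ccc2ccccc2c1)[C@@H](C)[C@@H](OCc1ccc(OC)cc1)B1O[C@@H](C2CCCCC2)[C@@H](O1)C1CCCCC1 | intermediate (not isolated)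
16 | (4S,5S)-4,5-dicyclohexyl-2-[(1S,2S,3S,4R)-5,5-dimethoxy-1-(4-methoxybenzyloxy)-2,4-dimethyl-3-(naphthalen-2-ylmethoxy)pentyl]-1,3,2-dioxaborolane | COC(OC)[C@H](C)[C@@H](OCc1ccc2ccccc2c1)[C@@H](C)[C@@H](OCc1ccc(OC)cc1)B1O[C@@H](C2CCCCC2)[C@@H](O1)C1CCCCC1 | intermediate
17 | methyl (R)-3-hydroxy-2-methylpropanoate | COC(=O)[C@H](C)CO | starting material
18 | methyl (R)-3-(tert-butyldiphenylsilyloxy)-2-methylpropanoate | COC(=O)[C@H](C)CO[Si](c1ccccc1)(c1ccccc1)C(C)(C)C | intermediate
19 | (R)-3-(tert-butyldiphenylsilyloxy)-2-methylpropanal | O=C[C@H](C)CO[Si](c1ccccc1)(c1ccccc1)C(C)(C)C | intermediate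
20 | ethyltriphenylphosphonium iodide | CC[P+](c1ccccc1)(c1ccccc1)c1ccccc1.[I-] | starting material
21 | tert-butyl{[(2S,3Z)-4-iodo-2-methylpent-3-enyl]oxy}diphenylsilane | C/C(I)=C/[C@H](C)CO[Si](c1ccccc1)(c1ccccc1)C(C)(C)C | intermediate
22 | lithium borate from 16 and the alkenyllithium of 21 (boron bears C11, C12 and the diol; boron cis to C14 on the alkene) | [Li+].COC(OC)[C@H](C)[C@@H](OCc1ccc2ccccc2c1)[C@@H](C)[C@@H](OCc1ccc(OC)cc1)[B-]1(O[C@@H](C2CCCCC2)[C@@H](O1)C1CCCCC1)/C(C)=C\[C@H](C)CO[Si](c1ccccc1)(c1ccccc1)C(C)(C)C | intermediate (not isolated)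
23 | C13-iodo C12-boronate (anti adduct; both anti diastereomers at C12/C13, not specified in the SMILES) | COC(OC)[C@H](C)[C@@H](OCc1ccc2ccccc2c1)[C@@H](C)[C@@H](OCc1ccc(OC)cc1)C(C)(B1O[C@@H](C2CCCCC2)[C@@H](O1)C1CCCCC1)C(I)[C@H](C)CO[Si](c1ccccc1)(c1ccccc1)C(C)(C)C | intermediate (not isolated)
24 | tert-butyl{[(2S,3E,5R,6R,7S,8R)-9,9-dimethoxy-5-(4-methoxybenzyloxy)-2,4,6,8-tetramethyl-7-(naphthalen-2-ylmethoxy)non-3-enyl]oxy}diphenylsilane | COC(OC)[C@H](C)[C@@H](OCc1ccc2ccccc2c1)[C@@H](C)[C@@H](OCc1ccc(OC)cc1)/C(C)=C/[C@H](C)CO[Si](c1ccccc1)(c1ccccc1)C(C)(C)C | intermediate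
25 | (2R,3S,4R,5R,6E,8S)-9-(tert-butyldiphenylsilyloxy)-5-(4-methoxybenzyloxy)-2,4,6,8-tetramethyl-3-(naphthalen-2-ylmethoxy)non-6-enal | O=C[C@H](C)[C@@H](OCc1ccc2ccccc2c1)[C@@H](C)[C@@H](OCc1ccc(OC)cc1)/C(C)=C/[C@H](C)CO[Si](c1ccccc1)(c1ccccc1)C(C)(C)C | intermediate
26 | 4-methylheptane-3,5-dione | CCC(=O)C(C)C(=O)CC | starting material
27 | C7-hydroxy C3,C5-diketone, backbone C1–C15, C9 2-naphthylmethyl ether, C11 4-methoxybenzyl ether, C15 silyl ether; C8–C14 as in 25, mixture at C4, C6 and C7 | CCC(=O)C(C)C(=O)C(C)C(O)[C@H](C)[C@@H](OCc1ccc2ccccc2c1)[C@@H](C)[C@@H](OCc1ccc(OC)cc1)/C(C)=C/[C@H](C)CO[Si](c1ccccc1)(c1ccccc1)C(C)(C)C | intermediate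
28 | C3,C5,C7-triketone from 27 (keto–enol and C4/C6 epimer mixture) | CCC(=O)C(C)C(=O)C(C)C(=O)[C@H](C)[C@@H](OCc1ccc2ccccc2c1)[C@@H](C)[C@@H](OCc1ccc(OC)cc1)/C(C)=C/[C@H](C)CO[Si](c1ccccc1)(c1ccccc1)C(C)(C)C | intermediate (not isolated)
29 | 2-[(2R,3S,4R,5R,6E,8S)-9-(tert-butyldiphenylsilyloxy)-5-(4-methoxybenzyloxy)-4,6,8-trimethyl-3-(naphthalen-2-ylmethoxy)non-6-en-2-yl]-6-ethyl-3,5-dimethyl-4H-pyran-4-one | CCc1oc([C@H](C)[C@@H](OCc2ccc3ccccc3c2)[C@@H](C)[C@@H](OCc2ccc(OC)cc2)/C(C)=C/[C@H](C)CO[Si](c2ccccc2)(c2ccccc2)C(C)(C)C)c(C)c(=O)c1C | intermediate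
30 | C15 alcohol: 29 with the silyl ether replaced by OH (configuration unchanged) | CCc1oc([C@H](C)[C@@H](OCc2ccc3ccccc3c2)[C@@H](C)[C@@H](OCc2ccc(OC)cc2)/C(C)=C/[C@H](C)CO)c(C)c(=O)c1C | intermediate
31 | (R)-4-benzyl-3-propionyloxazolidin-2-one | CCC(=O)N1[C@H](Cc2ccccc2)COC1=O | starting material
32 | propanal | CCC=O | starting material
33 | (R)-4-benzyl-3-[(2R,3S)-3-hydroxy-2-methylpentanoyl]oxazolidin-2-one | O=C1OC[C@@H](Cc2ccccc2)N1C(=O)[C@H](C)[C@@H](O)CC | intermediate
34 | (2R,3S)-3-hydroxy-N-methoxy-N,2-dimethylpentanamide | CON(C)C(=O)[C@H](C)[C@@H](O)CC | intermediate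
35 | (2R,3S)-3-(tert-butyldimethylsilyloxy)-N-methoxy-N,2-dimethylpentanamide | CON(C)C(=O)[C@H](C)[C@@H](O[Si](C)(C)C(C)(C)C)CC | intermediate
36 | pentan-3-one | CCC(=O)CC | starting material
37 | (6R,7S)-7-(tert-butyldimethylsilyloxy)-4,6-dimethylnonane-3,5-dione (C4 epimers) | CCC(=O)C(C)C(=O)[C@H](C)[C@@H](O[Si](C)(C)C(C)(C)C)CC | intermediate
38 | (2S,3E,5R,6R,7S,8R)-8-(6-ethyl-3,5-dimethyl-4-oxo-4H-pyran-2-yl)-5-(4-methoxybenzyloxy)-2,4,6-trimethyl-7-(naphthalen-2-ylmethoxy)non-3-enal | CCc1oc([C@H](C)[C@@H](OCc2ccc3ccccc3c2)[C@@H](C)[C@@H](OCc2ccc(OC)cc2)/C(C)=C/[C@H](C)C=O)c(C)c(=O)c1C | intermediate (not isolated)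
39 | C15-hydroxy C17,C19-diketone with ring B, C9 2-naphthylmethyl ether, C11 4-methoxybenzyl ether, C21 tert-butyldimethylsilyl ether; mixture at C15, C16 and C18 | CCc1oc([C@H](C)[C@@H](OCc2ccc3ccccc3c2)[C@@H](C)[C@@H](OCc2ccc(OC)cc2)/C(C)=C/[C@H](C)C(O)C(C)C(=O)C(C)C(=O)[C@H](C)[C@@H](O[Si](C)(C)C(C)(C)C)CC)c(C)c(=O)c1C | intermediate
40 | C15,C17,C19-triketone from 39 (keto–enol and C16/C18 epimer mixture) | CCc1oc([C@H](C)[C@@H](OCc2ccc3ccccc3c2)[C@@H](C)[C@@H](OCc2ccc(OC)cc2)/C(C)=C/[C@H](C)C(=O)C(C)C(=O)C(C)C(=O)[C@H](C)[C@@H](O[Si](C)(C)C(C)(C)C)CC)c(C)c(=O)c1C | intermediate (not isolated)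
41 | bis-pyranone (8R,9S,10R,11R,12E,14S,20R,21S) with C9 2-naphthylmethyl ether, C11 4-methoxybenzyl ether, C21 tert-butyldimethylsilyl ether | CCc1oc([C@H](C)[C@@H](OCc2ccc3ccccc3c2)[C@@H](C)[C@@H](OCc2ccc(OC)cc2)/C(C)=C/[C@H](C)c2oc([C@H](C)[C@@H](O[Si](C)(C)C(C)(C)C)CC)c(C)c(=O)c2C)c(C)c(=O)c1C | intermediate
42 | C11 alcohol: 41 with the 4-methoxybenzyl ether replaced by OH (configuration unchanged) | CCc1oc([C@H](C)[C@@H](OCc2ccc3ccccc3c2)[C@@H](C)[C@@H](O)/C(C)=C/[C@H](C)c2oc([C@H](C)[C@@H](O[Si](C)(C)C(C)(C)C)CC)c(C)c(=O)c2C)c(C)c(=O)c1C | intermediate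
43 | propionic anhydride | CCC(=O)OC(=O)CC | starting material
44 | C11 propionate of 42 (C9 2-naphthylmethyl ether, C21 silyl ether) | CCc1oc([C@H](C)[C@@H](OCc2ccc3ccccc3c2)[C@@H](C)[C@@H](OC(=O)CC)/C(C)=C/[C@H](C)c2oc([C@H](C)[C@@H](O[Si](C)(C)C(C)(C)C)CC)c(C)c(=O)c2C)c(C)c(=O)c1C | intermediate
45 | C9 alcohol: 44 with the 2-naphthylmethyl ether replaced by OH (configuration unchanged) | CCc1oc([C@H](C)[C@@H](O)[C@@H](C)[C@@H](OC(=O)CC)/C(C)=C/[C@H](C)c2oc([C@H](C)[C@@H](O[Si](C)(C)C(C)(C)C)CC)c(C)c(=O)c2C)c(C)c(=O)c1C | intermediate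
46 | acetic anhydride | CC(=O)OC(C)=O | starting material
47 | C9 acetate, C11 propionate, C21 tert-butyldimethylsilyl ether (the target silylated at C21) | CCc1oc([C@H](C)[C@@H](OC(C)=O)[C@@H](C)[C@@H](OC(=O)CC)/C(C)=C/[C@H](C)c2oc([C@H](C)[C@@H](O[Si](C)(C)C(C)(C)C)CC)c(C)c(=O)c2C)c(C)c(=O)c1C | intermediate
48 | CNP0265513.2: (8R,9S,10R,11R,12E,14S,20R,21S) C9 acetate, C11 propionate, C21 alcohol bis-pyranone | CCC(=O)O[C@@H](/C(C)=C/[C@H](C)c1oc([C@H](C)[C@@H](O)CC)c(C)c(=O)c1C)[C@H](C)[C@H](OC(C)=O)[C@@H](C)c1oc(CC)c(C)c(=O)c1C | target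

**Step count and risks**

Total step count: 23 (step 3 counted as one telescoped step of three cycles).
Longest linear sequence: 16 steps (steps 1–4, 8–12, 17–23).

Steps most likely to fail:

1. Step 8 (bears the label "Proposed new method:"). The hindered α-alkoxy boron centre may not be fully converted into the borate, and the electron-poor α-alkoxyalkyl group may migrate too slowly after iodination, so that the alkenyl group is simply cleaved from boron and 16 is returned or degraded.

2. Step 17. The basic dianion may enolise aldehyde 38 instead of adding to it, which would scramble C14 or move the C12=C13 double bond into conjugation. The fallback replaces the strongly basic enolate by a Lewis-acid-mediated addition, sets out from 37 (with 38 made from 30 as before) and comes back at 39. Diketone 37 is converted (Me3SiCl, Et3N; then LiN(i-Pr)2, Me3SiCl) into its bis(trimethylsilyl) dienol ether F1, which should add to 38 through C16 in a BF3·OEt2-mediated Mukaiyama aldol reaction at −78 °C; aqueous work-up gives 39.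

3. Step 19. The oxidant may fail to discriminate between the two arylmethyl ethers, so that the C9 2-naphthylmethyl ether is cleaved alongside the C11 4-methoxybenzyl ether, or the liberated allylic alcohol is oxidised further. The fallback gives up orthogonal ether cleavage in favour of steric differentiation of the free diol, sets out from 41 and comes back at 45. Excess DDQ (CH2Cl2/H2O, rt) removes both ethers to give the C9,C11-diol F2. The allylic C11 hydroxyl, flanked by the planar C12 and less shielded than the C9 hydroxyl between two methyl-bearing carbons next to ring B, should be acylated first by propionyl chloride (1 equiv) with 2,4,6-collidine in CH2Cl2 at −78 °C. This gives 45, from which steps 22 and 23 follow.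

**Further compounds**

F1 | step 17 | bis(trimethylsilyl) dienol ether of 37: (6R,7S)-7-(tert-butyldimethylsilyloxy)-4,6-dimethyl-3,5-bis(trimethylsilyloxy)nona-2,4-diene | CC=C(O[Si](C)(C)C)C(C)=C(O[Si](C)(C)C)[C@H](C)[C@@H](O[Si](C)(C)C(C)(C)C)CC
F2 | step 19 | C9,C11-diol: 41 with both arylmethyl ethers replaced by OH (C21 silyl ether retained) | CCc1oc([C@H](C)[C@@H](O)[C@@H](C)[C@@H](O)/C(C)=C/[C@H](C)c2oc([C@H](C)[C@@H](O[Si](C)(C)C(C)(C)C)CC)c(C)c(=O)c2C)c(C)c(=O)c1C
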